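Overview: the target is read as (1'R,5E). It has one ring, a 2(5H)-furanone (O1, C2=O, C3, C4–Br, C5), an exocyclic C5=C6HBr with Br on the C4 side, and the C1' acetate on C3.
C6–Br is disconnected last, to a (Z)-C6–SiMe3 group. Anti addition of Br2 followed by anti Si/Br elimination inverts the geometry and gives the crowded E-bromide.
Key disconnection: the ring C3=C4 double bond. The enabling feature is that O1 sits on C5, the middle carbon of the unit C4–C5–C6, and that its ring neighbour C4 is an sp2 carbon bearing only Br. The furanone is therefore a disguised 3-bromopropargyl ester (acyloxy slid from C6 to C5, bromoalkyne terminus = carbenoid C4), and C3 is a diazo carbon that couples with C4 under loss of N2.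
The acyclic precursor, 3-bromo-1-(trimethylsilyl)prop-2-ynyl (R)-3-acetoxy-2-diazohexanoate, comes from a diazoacetate and butanal by a catalytic asymmetric aldol addition that sets C1'.
Ring order: the butenolide is the only ring, it is formed in the key step, and no ring exists before it.

Key step: step 7

Assumption: one enantiomer of ProPhenol, not assigned in advance, is taken to guide the diazoacetate to the Si face of butanal. Both ligand antipodes are commercial, so an MTPA ester check of 9 allows the right one to be picked without changing the route.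

Step 1
Reactants: 1 3-(trimethylsilyl)prop-2-yn-1-ol
Product: 3 1,3-bis(trimethylsilyl)prop-2-yn-1-ol (racemic), via silyl ether 2 (not isolated)
Conditions: n-BuLi (1.0 equiv), THF, −78 °C; Me3SiCl (1.0 equiv), to 0 °C; t-BuLi (1.2 equiv), −78 to −45 °C; AcOH quench at −78 °C
Reagents that add atoms: chlorotrimethylsilane, C[Si](C)(C)Cl
Why: O-silylation followed by a retro-Brook rearrangement (1,2 shift of silicon from O to the lithiated propargylic carbon, driven by the stronger O–Li bond) is established for 2-alkynyl silyl ethers, and the new carbinol centre may be racemic because it becomes the sp2 carbon C6 in step 7.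

Step 2
Reactants: 3 1,3-bis(trimethylsilyl)prop-2-yn-1-ol; 4 bromoacetyl bromide
Product: 5 1,3-bis(trimethylsilyl)prop-2-yn-1-yl bromoacetate (racemic)
Conditions: pyridine (1.2 equiv), CH2Cl2, −20 to 0 °C
Reagents that add atoms: none
Why: Simple O-acylation of a secondary alcohol by an acid bromide, run under a weak base so that no alkoxide is formed that could trigger a forward Brook rearrangement.

Step 3
Reactants: 5 1,3-bis(trimethylsilyl)prop-2-yn-1-yl bromoacetate
Product: 6 3-bromo-1-(trimethylsilyl)prop-2-yn-1-yl bromoacetate (racemic)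
Conditions: NBS (1.1 equiv), AgNO3 (20 mol %), acetone, 20 °C, dark
Reagents that add atoms: N-bromosuccinimide, O=C1CCC(=O)N1Br
Why: Silver-catalysed desilylative bromination of an alkynylsilane by NBS proceeds through the silver acetylide and therefore exchanges only the sp C–Si bond, leaving the sp3 C–Si bond and the bromoacetate untouched.

Step 4
Reactants: 6 3-bromo-1-(trimethylsilyl)prop-2-yn-1-yl bromoacetate
Product: 7 3-bromo-1-(trimethylsilyl)prop-2-yn-1-yl diazoacetate (racemic)
Conditions: TsNHNHTs (2 equiv), DBU (5 equiv), THF, 0 °C, 15 min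
Reagents that add atoms: N,N'-ditosylhydrazine, Cc1ccc(cc1)S(=O)(=O)NNS(=O)(=O)c1ccc(C)cc1
Why: Diazoacetate synthesis from a bromoacetate: N-alkylation of N,N'-ditosylhydrazine and two base-induced sulfinate eliminations deliver the diazo group within minutes at 0 °C, which spares the bromoalkyne and the silyl ester carbon.

Step 5
Reactants: 7 3-bromo-1-(trimethylsilyl)prop-2-yn-1-yl diazoacetate; 8 butanal
Product: 9 3-bromo-1-(trimethylsilyl)prop-2-yn-1-yl (3R)-2-diazo-3-hydroxyhexanoate (two epimers at the silyl ester carbon)
Conditions: Bu2Mg (10 mol %), ProPhenol [2,6-bis{[2-(hydroxydiphenylmethyl)pyrrolidin-1-yl]methyl}-4-methylphenol, 5 mol %, enantiomer chosen for the 3R configuration of the product], cis-cyclopentane-1,2-diol (5 mol %), THF, −20 °C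
Reagents that add atoms: none
Why: Catalytic asymmetric aldol-type addition of a diazoacetate to an aldehyde under a dinuclear magnesium ProPhenol catalyst, in which the chiral pocket guides the diazo carbon to the Si face of butanal and so sets (R)-C1', while the racemic ester carbon only doubles the product into two epimers that converge in step 7.

Step 6
Reactants: 9 3-bromo-1-(trimethylsilyl)prop-2-yn-1-yl (3R)-2-diazo-3-hydroxyhexanoate
Product: 10 3-bromo-1-(trimethylsilyl)prop-2-yn-1-yl (3R)-3-acetoxy-2-diazohexanoate
Conditions: Ac2O (1.5 equiv), pyridine, DMAP (5 mol %), CH2Cl2, 0 to 20 °C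
Reagents that add atoms: acetic anhydride, CC(=O)OC(C)=O
Why: DMAP-catalysed acetylation leaves the C1'–O bond intact so that (R) is retained, and the product cannot eliminate acetic acid toward C3 because the diazo carbon bears no hydrogen.

Step 7
Reactants: 10 3-bromo-1-(trimethylsilyl)prop-2-yn-1-yl (3R)-3-acetoxy-2-diazohexanoate
Product: 13 (1R)-1-{(5Z)-4-bromo-2-oxo-5-[(trimethylsilyl)methylidene]-2,5-dihydrofuran-3-yl}butyl acetate, via gold carbenoid 11 (not isolated), via aurated diazonium ion 12 (not isolated)
Conditions: (IPr)AuNTf2 (5 mol %; IPr = 1,3-bis(2,6-diisopropylphenyl)imidazol-2-ylidene, NTf2 = bis(trifluoromethanesulfonyl)imide), 4 Å MS, ClCH2CH2Cl, slow addition of 10 (final 0.005 M), 25 to 40 °C, dark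
Reagents that add atoms: none
Why: Proposed new method: the cationic gold centre binds the bromoalkyne of 10, the Lewis-basic diazoester carbonyl oxygen adds 5-exo-dig to the inner alkyne carbon (the future C5) and the resulting 1,3-dioxolenium ion opens at the old C6–O bond, so that the acyloxy group slides from C6 to C5 and the bromoalkyne terminus becomes the carbenoid carbon C4 of 11. After rotation about the C2–O1 bond the nucleophilic diazo carbon C3 adds to C4 to give the β-aurated diazonium ion 12, which expels N2 and the gold cation in one anti elimination and thereby writes the C3=C4 double bond with bromine already in place on C4. The closest known reaction types are the halogen-directed gold-catalysed 1,2-acyloxy migration of 3-halopropargyl carboxylates, the gold-catalysed cross-coupling of a gold carbene with a diazo ester to a tetrasubstituted alkene, and the cationic gold activation of propargyl diazoacetates that leaves the diazo group intact; new is only their merger, with the migrating acyl group itself carrying the diazo nucleophile. The single ring, the butenolide, closes in a 5-exo-trig mode with respect to the C4=Au bond, C3 acting through its exocyclic C=N2 unit. No stereocentre is created: C1' stays (R) because it is never ionised (C–Au hyperconjugation makes loss of N2 from 12 faster than a hydride or acetoxy shift), the racemic silyl ester carbon becomes sp2 C6, and C5=C6 should form Z (Si syn to O1) because in the configurationally mobile carbenoid the silyl group turns away from the Br- and Au-bearing C4. The step needs alkyne activation ahead of diazo decomposition, 1,2- ahead of 1,3-migration, and attack at C4 instead of the vinylogous terminus C6; these rest on the alkynophilic NHC gold cation at high dilution, on the bromine at the alkyne terminus, and on the C6 silyl group, which shields that terminus and, lying in the nodal plane, offers its positive charge no stabilisation.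

Step 8
Reactants: 13 (1R)-1-{(5Z)-4-bromo-2-oxo-5-[(trimethylsilyl)methylidene]-2,5-dihydrofuran-3-yl}butyl acetate
Product: 15 acetoxyfimbrolide, (1R)-1-[(5E)-4-bromo-5-(bromomethylidene)-2-oxo-2,5-dihydrofuran-3-yl]butyl acetate, via anti dibromide 14 (not isolated)
Conditions: Br2 (1.0 equiv), CH2Cl2, −78 °C, dark; then Bu4NF (1.0 equiv, THF), −78 °C, slow addition
Reagents that add atoms: bromine, BrBr
Why: Bromodesilylation of a vinylsilane in its stereospecific two-stage form, anti addition of Br2 through the bromonium ion (kept bridged by the electron-poor lactone, low temperature and non-polar medium) followed by fluoride-triggered anti elimination of silicon and the C5 bromide, replaces Si by Br under inversion, so that the Z-silane gives the E-bromide with Br syn to C4, and C1' is not involved.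

Compound list
1 | 3-(trimethylsilyl)prop-2-yn-1-ol | C[Si](C)(C)C#CCO | starting material
2 | trimethyl{[3-(trimethylsilyl)prop-2-yn-1-yl]oxy}silane (silyl ether) | C[Si](C)(C)C#CCO[Si](C)(C)C | intermediate
3 | 1,3-bis(trimethylsilyl)prop-2-yn-1-ol (racemic) | C[Si](C)(C)C#CC(O)[Si](C)(C)C | intermediate
4 | bromoacetyl bromide | O=C(Br)CBr | starting material
5 | 1,3-bis(trimethylsilyl)prop-2-yn-1-yl bromoacetate (racemic) | C[Si](C)(C)C#CC(OC(=O)CBr)[Si](C)(C)C | intermediate
6 | 3-bromo-1-(trimethylsilyl)prop-2-yn-1-yl bromoacetate (racemic) | BrC#CC(OC(=O)CBr)[Si](C)(C)C | intermediate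
7 | 3-bromo-1-(trimethylsilyl)prop-2-yn-1-yl diazoacetate (racemic) | [N-]=[N+]=CC(=O)OC(C#CBr)[Si](C)(C)C | intermediate
8 | butanal | CCCC=O | starting material
9 | 3-bromo-1-(trimethylsilyl)prop-2-yn-1-yl (3R)-2-diazo-3-hydroxyhexanoate (epimers at the silyl ester carbon) | CCC[C@@H](O)C(=[N+]=[N-])C(=O)OC(C#CBr)[Si](C)(C)C | intermediate
10 | 3-bromo-1-(trimethylsilyl)prop-2-yn-1-yl (3R)-3-acetoxy-2-diazohexanoate (epimers at the silyl ester carbon) | CCC[C@@H](OC(C)=O)C(=[N+]=[N-])C(=O)OC(C#CBr)[Si](C)(C)C | intermediate
11 | gold carbenoid after the 1,2-acyloxy shift (cation of the NTf2 salt; Z enol ester, C4 = C(Br)=Au(IPr)) | CCC[C@@H](OC(C)=O)C(=[N+]=[N-])C(=O)O/C(=C\[Si](C)(C)C)C(Br)=[Au]c1n(-c2c(C(C)C)cccc2C(C)C)cc[n+]1-c1c(C(C)C)cccc1C(C)C | intermediate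
12 | cyclised β-aurated diazonium ion (cation of the NTf2 salt; transient C3 and C4 centres undefined) | CCC[C@@H](OC(C)=O)C1([N+]#N)C(=O)O/C(=C\[Si](C)(C)C)C1(Br)[Au-]c1n(-c2c(C(C)C)cccc2C(C)C)cc[n+]1-c1c(C(C)C)cccc1C(C)C | intermediate
13 | (1R)-1-{(5Z)-4-bromo-2-oxo-5-[(trimethylsilyl)methylidene]-2,5-dihydrofuran-3-yl}butyl acetate | CCC[C@@H](OC(C)=O)C1=C(Br)/C(=C/[Si](C)(C)C)OC1=O | intermediate
14 | (1R)-1-{4,5-dibromo-5-[bromo(trimethylsilyl)methyl]-2-oxo-2,5-dihydrofuran-3-yl}butyl acetate, anti adduct (the 5R,αR face isomer is shown; the 5S,αS face isomer forms beside it and gives the same alkene) | CCC[C@@H](OC(C)=O)C1=C(Br)[C@@](Br)([C@@H](Br)[Si](C)(C)C)OC1=O | intermediate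
15 | acetoxyfimbrolide, (1R)-1-[(5E)-4-bromo-5-(bromomethylidene)-2-oxo-2,5-dihydrofuran-3-yl]butyl acetate | CCC[C@@H](OC(C)=O)C1=C(Br)/C(=C\Br)OC1=O | target

Total step count: 8. Longest linear sequence: 8 steps (from 1).

Steps most likely to fail

**Step 7.** Three things may go wrong:
- Gold may decompose the diazo group before it activates the alkyne, followed by a hydride shift to an enol acetate.
- The acyloxy group may migrate 1,3 to a bromoallenyl ester.
- C3 may attack the silyl-bearing allyl terminus.

The fallback uses known chemistry and closes the lactone at O1–C5 instead. It sets out from butanal 8 and comes back to the route at 13.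
- Butanal 8 and commercial tert-butyl diazoacetate give, under the conditions of step 5, tert-butyl (3R)-2-diazo-3-hydroxyhexanoate F1.
- Acetylation as in step 6 gives tert-butyl (3R)-3-acetoxy-2-diazohexanoate F2.
- Dimethyldioxirane in acetone at 0 °C oxidises the diazo carbon to tert-butyl (3R)-3-acetoxy-2-oxohexanoate F3.
- Ramirez olefination of the activated ketone (CBr4, PPh3, CH2Cl2, 0 °C) gives tert-butyl 2-[(1R)-1-acetoxybutyl]-3,3-dibromoacrylate F4.
- CF3CO2H in CH2Cl2 frees 2-[(1R)-1-acetoxybutyl]-3,3-dibromoacrylic acid F5.
- Sonogashira coupling with ethynyltrimethylsilane (Pd(PPh3)4, CuI, Et3N, MeCN, 20 °C) should take place at the C–Br bond trans to the branched side chain, which is the one cis to CO2H. This gives (2E)-2-[(1R)-1-acetoxybutyl]-3-bromo-5-(trimethylsilyl)pent-2-en-4-ynoic acid F6.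
- F6 lactonises in the same flask by anti 5-exo-dig addition of the carboxylate and a proton across the alkyne, giving the Z-silane 13.

**Step 8.** The bromonium ion may open to a β-silyl-stabilised open cation. Bond rotation then leads to substitution with retention and the E geometry is lost.

The fallback is stereoconvergent. It sets out from 13 and comes back at 15.
- Br2 (1 equiv) in CH2Cl2 at 20 °C replaces silicon without regard to geometry and gives (1R)-1-[4-bromo-5-(bromomethylidene)-2-oxo-2,5-dihydrofuran-3-yl]butyl acetate as an E/Z mixture F7.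
- A second equivalent of Br2 adds across C5=C6 to give (1R)-1-[4,5-dibromo-5-(dibromomethyl)-2-oxo-2,5-dihydrofuran-3-yl]butyl acetate F8.
- Et3N removes HBr to give (1R)-1-[4-bromo-5-(dibromomethylidene)-2-oxo-2,5-dihydrofuran-3-yl]butyl acetate F9, in which the geometry question has vanished.
- Palladium-catalysed hydrogenolysis of the 1,1-dibromoalkene (Pd(PPh3)4, Bu3SnH 1.0 equiv, toluene, 20 °C) then removes the exposed bromine syn to O1. Zerovalent palladium inserts into the C–Br bond trans to the larger neighbour, and the C4–Br bond is shielded on both flanks. The bromine syn to C4 stays, which gives 15.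

**Step 5.** Facial selectivity may be poor, or turnover slow, with an unbranched aliphatic aldehyde and the bulky new ester.

The fallback replaces asymmetric C–C bond formation by kinetic resolution. It sets out from 7 and 8 and comes back at 10.
- DBU (10 mol %) in MeCN catalyses the uncontrolled aldol addition to 3-bromo-1-(trimethylsilyl)prop-2-yn-1-yl 2-diazo-3-hydroxyhexanoate racemic at C3 F10.
- Candida antarctica lipase B with vinyl acetate in MTBE acetylates the (R)-carbinol faster (large diazoester side, medium propyl side). This gives 10 directly.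
- The unreacted 3-bromo-1-(trimethylsilyl)prop-2-yn-1-yl (3S)-2-diazo-3-hydroxyhexanoate F11 is removed by chromatography.

Further compounds
F1 | step 7 | tert-butyl (3R)-2-diazo-3-hydroxyhexanoate | CCC[C@@H](O)C(=[N+]=[N-])C(=O)OC(C)(C)C
F2 | step 7 | tert-butyl (3R)-3-acetoxy-2-diazohexanoate | CCC[C@@H](OC(C)=O)C(=[N+]=[N-])C(=O)OC(C)(C)C
F3 | step 7 | tert-butyl (3R)-3-acetoxy-2-oxohexanoate | CCC[C@@H](OC(C)=O)C(=O)C(=O)OC(C)(C)C
F4 | step 7 | tert-butyl 2-[(1R)-1-acetoxybutyl]-3,3-dibromoacrylate | CCC[C@@H](OC(C)=O)C(=C(Br)Br)C(=O)OC(C)(C)C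
F5 | step 7 | 2-[(1R)-1-acetoxybutyl]-3,3-dibromoacrylic acid | CCC[C@@H](OC(C)=O)C(=C(Br)Br)C(=O)O
F6 | step 7 | (2E)-2-[(1R)-1-acetoxybutyl]-3-bromo-5-(trimethylsilyl)pent-2-en-4-ynoic acid | CCC[C@@H](OC(C)=O)/C(C(=O)O)=C(\Br)C#C[Si](C)(C)C
F7 | step 8 | (1R)-1-[4-bromo-5-(bromomethylidene)-2-oxo-2,5-dihydrofuran-3-yl]butyl acetate as an E/Z mixture | CCC[C@@H](OC(C)=O)C1=C(Br)C(=CBr)OC1=O
F8 | step 8 | (1R)-1-[4,5-dibromo-5-(dibromomethyl)-2-oxo-2,5-dihydrofuran-3-yl]butyl acetate | CCC[C@@H](OC(C)=O)C1=C(Br)C(Br)(C(Br)Br)OC1=O
F9 | step 8 | (1R)-1-[4-bromo-5-(dibromomethylidene)-2-oxo-2,5-dihydrofuran-3-yl]butyl acetate | CCC[C@@H](OC(C)=O)C1=C(Br)C(=C(Br)Br)OC1=O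
F10 | step 5 | 3-bromo-1-(trimethylsilyl)prop-2-yn-1-yl 2-diazo-3-hydroxyhexanoate racemic at C3 | CCCC(O)C(=[N+]=[N-])C(=O)OC(C#CBr)[Si](C)(C)C
F11 | step 5 | 3-bromo-1-(trimethylsilyl)prop-2-yn-1-yl (3S)-2-diazo-3-hydroxyhexanoate | CCC[C@H](O)C(=[N+]=[N-])C(=O)OC(C#CBr)[Si](C)(C)C
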